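**Strategy**

1. Retrosynthetic cuts: first the oxirane O–CH2 bond (back to a tertiary bromohydrin), then the two ester C–O bonds, then the C–Br bond with re-formation of an oxetane O–CH2 bond, and last the aryl–C bond to the carbonyl carbon of oxetan-3-one.
2. Enabling feature: C2 of the oxirane is a quaternary carbon bonded to the benzene ring, to the oxirane oxygen and to two oxygen-bearing methylenes (the ring CH2 and the CH2 carrying the 3-methylbutanoate). Joining these two CH2 groups through one oxygen gives an achiral 3-aryloxetan-3-ol in which they are enantiotopic.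
3. Forward order: the benzene ring is bought and brominated, and the four-membered ring is bought as oxetan-3-one and attached intact by aryllithium addition. After phenol tigloylation and O-silylation, bromide opens the oxetane enantioselectively. Isovalerylation, desilylation and a 3-exo-tet closure then give the oxirane, the only ring made in the route.
4. Stereochemistry: the single stereocentre is set when a chiral squaramide selects one of the two oxetane CH2 groups of the achiral precursor. Its four bonds are not touched afterwards; the S label of the bromides becomes R in the epoxide only through the CIP ranking. The E alkene is bought with tigloyl chloride.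

Key step: step 5

Remark: the sense of induction on this substrate cannot be predicted with certainty, so the catalyst enantiomer that gives the (S)-bromide is chosen in a pilot run, with ee (chiral HPLC) and absolute configuration (anomalous-dispersion X-ray, bromine as heavy atom) to be checked at 11.

Step 1
Reactants: 1 4-methoxy-3-methylphenol
Product: 2 2-bromo-4-methoxy-5-methylphenol
Conditions: NBS (1.0 equiv), MeCN, 0 °C, dark
Reagents that add atoms: N-bromosuccinimide, O=C1CCC(=O)N1Br
Why: Electrophilic aromatic bromination, in which the free hydroxyl is the strongest director, its para position is taken by OMe, and of the two ortho sites the one para to the methyl group is open while the other is wedged between OH and CH3.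

Step 2
Reactants: 2 2-bromo-4-methoxy-5-methylphenol; 3 oxetan-3-one
Product: 6 3-(2-hydroxy-5-methoxy-4-methylphenyl)oxetan-3-ol, via lithium bromophenolate 4 (not isolated), via aryllithium phenolate 5 (not isolated)
Conditions: t-BuLi (3.1 equiv), THF, −78 °C; 3 (1.3 equiv), −78 to −40 °C; sat. aq NH4Cl, −40 °C
Reagents that add atoms: none
Why: O–H deprotonation followed by bromine–lithium exchange should give a C,O-dilithio species whose aryl carbon adds 1,2 to the strained, unhindered ketone (aryllithium addition to a ketone), and the cold, near-neutral quench with purification on amine-washed silica should spare the acid-labile oxetanol from attack by its own phenol.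

Step 3
Reactants: 6 3-(2-hydroxy-5-methoxy-4-methylphenyl)oxetan-3-ol; 7 (E)-2-methylbut-2-enoyl chloride (tigloyl chloride)
Product: 8 2-(3-hydroxyoxetan-3-yl)-4-methoxy-5-methylphenyl (E)-2-methylbut-2-enoate
Conditions: 7 (1.05 equiv), pyridine (3 equiv), CH2Cl2, −20 to 0 °C
Reagents that add atoms: none
Why: Einhorn acylation (acid chloride, pyridine) should take the phenol far faster than the tertiary alcohol, and pyridine in place of a trialkylamine avoids the vinylketene pathway that would deconjugate or isomerise the tiglate.

Step 4
Reactants: 8 2-(3-hydroxyoxetan-3-yl)-4-methoxy-5-methylphenyl (E)-2-methylbut-2-enoate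
Product: 9 4-methoxy-5-methyl-2-[3-(triethylsilyloxy)oxetan-3-yl]phenyl (E)-2-methylbut-2-enoate (achiral)
Conditions: TESOTf (1.3 equiv), 2,6-lutidine (2.5 equiv), CH2Cl2, −78 to −40 °C
Reagents that add atoms: triethylsilyl trifluoromethanesulfonate, CC[Si](CC)(CC)OS(=O)(=O)C(F)(F)F
Why: Silyl triflate with a hindered pyridine base is the standard silylation of tertiary alcohols and, in the cold buffered medium, should leave the oxetane and the aryl ester alone; the cap keeps the tertiary hydroxyl from liberating HBr in step 5 and keeps it distinct from the primary oxygen formed there.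

Step 5
Reactants: 9 4-methoxy-5-methyl-2-[3-(triethylsilyloxy)oxetan-3-yl]phenyl (E)-2-methylbut-2-enoate
Product: 11 2-[(2S)-1-bromo-3-hydroxy-2-(triethylsilyloxy)propan-2-yl]-4-methoxy-5-methylphenyl (E)-2-methylbut-2-enoate, via primary trimethylsilyl ether 10 (not isolated)
Conditions: TMSBr (1.5 equiv), 3-{[3,5-bis(trifluoromethyl)phenyl]amino}-4-({3,3-dimethyl-1-oxo-1-[2-(pyren-1-yl)pyrrolidin-1-yl]butan-2-yl}amino)cyclobut-3-ene-1,2-dione (5–10 mol%; the unlike diastereomer, as the antipode that gives the (S)-bromide), t-BuOMe, −80 °C; then pyridine (2 equiv)/MeOH, −80 to 0 °C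
Reagents that add atoms: bromotrimethylsilane, C[Si](C)(C)Br
Why: TMSBr silylates the oxetane oxygen while the two squaramide N–H bonds hold the bromide, so the anion reaches one ring CH2 of the O-silyl oxetanium ion as a chiral ion pair and displaces oxygen in an SN2 step driven by release of about 25 kcal/mol of ring strain; the γ-bromo trimethylsilyl ether 10 then loses its primary silyl group in the pyridinium-buffered methanol quench. The closest known reaction type is the hydrogen-bond-donor (anion-binding) catalysed enantioselective opening of 3-substituted and 3,3-disubstituted oxetanes with TMSBr. No ring is closed: one C–Br bond forms, one ring O–CH2 bond breaks, and the oxirane appears only in step 8. The former C3 becomes the quaternary stereocentre under catalyst control, because the catalyst-bound bromide picks one of the two enantiotopic CH2 groups and no bond to C3 itself changes. The step needs enantiotopic-group selectivity and a silent background reaction; the substrate offers two very different C3 substituents (a twisted ortho-acyloxyaryl ring against OSiEt3) for the catalyst to tell apart, primary carbons as the only sites of attack, and a capped tertiary oxygen that cannot generate HBr, while ionisation at C3 is held back by the two flanking CH2–O groups and the low temperature.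

Step 6
Reactants: 11 2-[(2S)-1-bromo-3-hydroxy-2-(triethylsilyloxy)propan-2-yl]-4-methoxy-5-methylphenyl (E)-2-methylbut-2-enoate; 12 3-methylbutanoyl chloride (isovaleryl chloride)
Product: 13 2-[(2S)-1-bromo-3-(3-methylbutanoyloxy)-2-(triethylsilyloxy)propan-2-yl]-4-methoxy-5-methylphenyl (E)-2-methylbut-2-enoate
Conditions: 12 (1.5 equiv), pyridine (4 equiv), CH2Cl2, −20 to 0 °C, 11 added to the premixed acylating agent
Reagents that add atoms: none
Why: Einhorn acylation of a primary alcohol, in which an excess of acyl chloride present from the start should let esterification outrun any transfer of the tigloyl group from the aryl oxygen to the new hydroxyl, and pyridine is too weak a base to re-close an oxetane from the γ-bromo alcohol.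

Step 7
Reactants: 13 2-[(2S)-1-bromo-3-(3-methylbutanoyloxy)-2-(triethylsilyloxy)propan-2-yl]-4-methoxy-5-methylphenyl (E)-2-methylbut-2-enoate
Product: 14 2-[(2S)-1-bromo-2-hydroxy-3-(3-methylbutanoyloxy)propan-2-yl]-4-methoxy-5-methylphenyl (E)-2-methylbut-2-enoate
Conditions: HF·pyridine, pyridine, THF, 0 °C to rt
Reagents that add atoms: none
Why: Fluoride-mediated Si–O cleavage under acidic buffering should remove the triethylsilyl group without touching the two esters or the primary bromide, whereas tetrabutylammonium fluoride is basic enough to cleave aryl esters; the stereocentre takes no part.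

Step 8
Reactants: 14 2-[(2S)-1-bromo-2-hydroxy-3-(3-methylbutanoyloxy)propan-2-yl]-4-methoxy-5-methylphenyl (E)-2-methylbut-2-enoate
Product: 15 4-methoxy-5-methyl-2-{(2R)-2-[(3-methylbutanoyloxy)methyl]oxiran-2-yl}phenyl (E)-2-methylbut-2-enoate (CNP0108422.1)
Conditions: Ag2O (2 equiv), 4 Å MS, CH2Cl2, 0 °C to rt, dark
Reagents that add atoms: none
Why: Silver-assisted intramolecular Williamson etherification (3-exo-tet), in which Ag2O pulls on the bromide while the neutral tertiary hydroxyl attacks the adjacent CH2, so that no free alkoxide is present to take an acyl group from either ester; only the O–CH2 bond forms, so the stereocentre keeps its geometry and its label changes from S to R.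

**Compound list**

1 | 4-methoxy-3-methylphenol | COc1ccc(O)cc1C | starting material
2 | 2-bromo-4-methoxy-5-methylphenol | Oc1cc(C)c(OC)cc1Br | intermediate
3 | oxetan-3-one | O=C1COC1 | starting material
4 | lithium 2-bromo-4-methoxy-5-methylphenolate | [Li]Oc1cc(C)c(OC)cc1Br | intermediate
5 | lithium 2-lithio-4-methoxy-5-methylphenolate | [Li]Oc1cc(C)c(OC)cc1[Li] | intermediate
6 | 3-(2-hydroxy-5-methoxy-4-methylphenyl)oxetan-3-ol | Oc1cc(C)c(OC)cc1C1(O)COC1 | intermediate
7 | (E)-2-methylbut-2-enoyl chloride (tigloyl chloride) | C/C=C(\C)C(=O)Cl | starting material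
8 | 2-(3-hydroxyoxetan-3-yl)-4-methoxy-5-methylphenyl (E)-2-methylbut-2-enoate | C/C=C(\C)C(=O)Oc1cc(C)c(OC)cc1C1(O)COC1 | intermediate
9 | 4-methoxy-5-methyl-2-[3-(triethylsilyloxy)oxetan-3-yl]phenyl (E)-2-methylbut-2-enoate | C/C=C(\C)C(=O)Oc1cc(C)c(OC)cc1C1(O[Si](CC)(CC)CC)COC1 | intermediate
10 | 2-[(2S)-1-bromo-2-(triethylsilyloxy)-3-(trimethylsilyloxy)propan-2-yl]-4-methoxy-5-methylphenyl (E)-2-methylbut-2-enoate | C/C=C(\C)C(=O)Oc1cc(C)c(OC)cc1[C@](O[Si](CC)(CC)CC)(CO[Si](C)(C)C)CBr | intermediate
11 | 2-[(2S)-1-bromo-3-hydroxy-2-(triethylsilyloxy)propan-2-yl]-4-methoxy-5-methylphenyl (E)-2-methylbut-2-enoate | C/C=C(\C)C(=O)Oc1cc(C)c(OC)cc1[C@](O[Si](CC)(CC)CC)(CO)CBr | intermediate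
12 | 3-methylbutanoyl chloride (isovaleryl chloride) | CC(C)CC(=O)Cl | starting material
13 | 2-[(2S)-1-bromo-3-(3-methylbutanoyloxy)-2-(triethylsilyloxy)propan-2-yl]-4-methoxy-5-methylphenyl (E)-2-methylbut-2-enoate | C/C=C(\C)C(=O)Oc1cc(C)c(OC)cc1[C@](O[Si](CC)(CC)CC)(COC(=O)CC(C)C)CBr | intermediate
14 | 2-[(2S)-1-bromo-2-hydroxy-3-(3-methylbutanoyloxy)propan-2-yl]-4-methoxy-5-methylphenyl (E)-2-methylbut-2-enoate | C/C=C(\C)C(=O)Oc1cc(C)c(OC)cc1[C@](O)(COC(=O)CC(C)C)CBr | intermediate
15 | 4-methoxy-5-methyl-2-{(2R)-2-[(3-methylbutanoyloxy)methyl]oxiran-2-yl}phenyl (E)-2-methylbut-2-enoate | C/C=C(\C)C(=O)Oc1cc(C)c(OC)cc1[C@]1(COC(=O)CC(C)C)CO1 | target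

**Totals**

Total step count: 8. Longest linear sequence: 8 steps (1 to 15); 3, 7 and 12 are purchased and enter directly.

**Steps most likely to fail**

Step 5. The catalyst may fail to discriminate the enantiotopic CH2 groups when C3 carries both a bulky silyloxy group and a twisted ortho-substituted aryl ring. The crowded oxetane may also open only at temperatures where uncatalysed bromide attack erodes the ee. The fallback differentiates the same pair of CH2–O arms with an enzyme on an open-chain prochiral triol. It sets out from 2 and comes back at 15.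
- The lithiation of step 2 is repeated and 5 is added to commercial 2,2-dimethyl-1,3-dioxan-5-one, which should give 5-(2-hydroxy-5-methoxy-4-methylphenyl)-2,2-dimethyl-1,3-dioxan-5-ol F1.
- Tigloylation with 7 and pyridine as in step 3 should give 2-(5-hydroxy-2,2-dimethyl-1,3-dioxan-5-yl)-4-methoxy-5-methylphenyl (E)-2-methylbut-2-enoate F2.
- Aqueous acetic acid at room temperature removes the acetonide to give 2-(1,2,3-trihydroxypropan-2-yl)-4-methoxy-5-methylphenyl (E)-2-methylbut-2-enoate F3.
- Lipase-catalysed monoacylation with vinyl 3-methylbutanoate in t-BuOMe (Burkholderia cepacia lipase or Candida antarctica lipase B, screened for the arm required) should give 2-[(2R)-1,2-dihydroxy-3-(3-methylbutanoyloxy)propan-2-yl]-4-methoxy-5-methylphenyl (E)-2-methylbut-2-enoate F4.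
- Mitsunobu cyclodehydration (PPh3, diisopropyl azodicarboxylate, THF, 0 °C) activates the remaining primary hydroxyl and lets the tertiary hydroxyl close the oxirane, giving 15.

Step 2. Bromine–lithium exchange on the electron-rich phenolate may be incomplete, the dianion may aggregate, the ketone may be enolised, and the oxetane may be opened by the neighbouring phenol during work-up. The fallback masks the phenol during the organometallic step. It sets out from 2 and comes back at 6.
- O-Allylation (allyl bromide, K2CO3, acetone, reflux) should give 1-bromo-5-methoxy-4-methyl-2-(prop-2-en-1-yloxy)benzene F5.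
- n-BuLi in THF at −78 °C should give [5-methoxy-4-methyl-2-(prop-2-en-1-yloxy)phenyl]lithium F6, which is kept cold to avoid cyclisation onto the allyl group.
- Addition of F6 to 3 should give 3-[5-methoxy-4-methyl-2-(prop-2-en-1-yloxy)phenyl]oxetan-3-ol F7.
- Deallylation with catalytic Pd(PPh3)4 (zerovalent palladium) and morpholine in THF at room temperature returns 6 under non-acidic conditions.

Step 8. Ring closure at the crowded centre may be overtaken by acyl transfer to the tertiary oxygen (1,2-shift of the flanking isovalerate, or transfer from the aryl tiglate). Silver-assisted ionisation may also be diverted into a 1,2-aryl shift or into rearrangement of the acid-sensitive aryl epoxide. The fallback closes the oxirane before the isovalerate is present, on a less crowded diol, and leaves a plain acylation as the last step. It sets out from 11 and comes back at 15.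
- HF·pyridine in THF should give 2-[(2S)-1-bromo-2,3-dihydroxypropan-2-yl]-4-methoxy-5-methylphenyl (E)-2-methylbut-2-enoate F8.
- Ag2O in CH2Cl2 should close this to 2-[(2S)-2-(hydroxymethyl)oxiran-2-yl]-4-methoxy-5-methylphenyl (E)-2-methylbut-2-enoate F9; three-membered closure by the tertiary oxygen should outrun four-membered closure by the primary one.
- Acylation of the primary hydroxyl with 12 and pyridine at −20 °C gives 15. The S label of F9 becomes R in 15 by priority change only.

Further compounds
F1 | step 5 | 5-(2-hydroxy-5-methoxy-4-methylphenyl)-2,2-dimethyl-1,3-dioxan-5-ol | Oc1cc(C)c(OC)cc1C1(O)COC(C)(C)OC1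
F2 | step 5 | 2-(5-hydroxy-2,2-dimethyl-1,3-dioxan-5-yl)-4-methoxy-5-methylphenyl (E)-2-methylbut-2-enoate | C/C=C(\C)C(=O)Oc1cc(C)c(OC)cc1C1(O)COC(C)(C)OC1
F3 | step 5 | 2-(1,2,3-trihydroxypropan-2-yl)-4-methoxy-5-methylphenyl (E)-2-methylbut-2-enoate | C/C=C(\C)C(=O)Oc1cc(C)c(OC)cc1C(O)(CO)CO
F4 | step 5 | 2-[(2R)-1,2-dihydroxy-3-(3-methylbutanoyloxy)propan-2-yl]-4-methoxy-5-methylphenyl (E)-2-methylbut-2-enoate | C/C=C(\C)C(=O)Oc1cc(C)c(OC)cc1[C@](O)(COC(=O)CC(C)C)CO
F5 | step 2 | 1-bromo-5-methoxy-4-methyl-2-(prop-2-en-1-yloxy)benzene | C=CCOc1cc(C)c(OC)cc1Br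
F6 | step 2 | [5-methoxy-4-methyl-2-(prop-2-en-1-yloxy)phenyl]lithium | C=CCOc1cc(C)c(OC)cc1[Li]
F7 | step 2 | 3-[5-methoxy-4-methyl-2-(prop-2-en-1-yloxy)phenyl]oxetan-3-ol | C=CCOc1cc(C)c(OC)cc1C1(O)COC1
F8 | step 8 | 2-[(2S)-1-bromo-2,3-dihydroxypropan-2-yl]-4-methoxy-5-methylphenyl (E)-2-methylbut-2-enoate | C/C=C(\C)C(=O)Oc1cc(C)c(OC)cc1[C@](O)(CO)CBr
F9 | step 8 | 2-[(2S)-2-(hydroxymethyl)oxiran-2-yl]-4-methoxy-5-methylphenyl (E)-2-methylbut-2-enoate | C/C=C(\C)C(=O)Oc1cc(C)c(OC)cc1[C@]1(CO)CO1
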